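The seven-membered ring C4–C5–C6–C7–C8–C9–C10 is cut into a two-carbon unit (C4=C5, the enone of a 4-substituted cyclohexenone that becomes the six-membered ring) and a five-carbon unit (C6–C10). In one acid-catalysed operation the enol silyl ether carbon C6 adds to C5 (closing the seven-membered ring C5–C11), and the resulting ring enol ether carbon C4 captures a cobalt-stabilised tertiary propargylic cation at C10. This closes the cyclobutane C4–C5–C11–C10 of the bicyclo[3.1.1]heptane. The precursor is a monocyclic enone whose C11 carries a siloxy-enyne chain as its Co2(CO)6 complex, with a tertiary methyl ether at C10; the complexed alkyne later delivers the cis-8,9-diol.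

Key step: step 7

Numbering: longipinane numbering of the target is used throughout: C1 ring C=O, C2=C3(CH3), C4 (CH next to C3), C5 (CH bearing C6), C6 (CMe2), C7 (O-angelate), C8 (O-2-methylbutanoate), C9 (OH), C10 (C–CH3), C11 (CH next to C1); the cyclobutane is C4, C5, C11, C10.

Remark: C10 is carried as a mixture of both epimers from step 3 to step 6 (no descriptor at that carbon in the SMILES); it becomes planar in step 7 and is then fixed by the ring system. Compound 4 is taken as commercially available.

Step 1
Reactants: 1 4-methylpent-1-yn-3-ol (racemic)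
Product: 2 4-methylpent-1-yn-3-one
Conditions: IBX, EtOAc, 75 °C
Reagents that add atoms: none
Why: Hypervalent-iodine oxidation of the secondary propargylic alcohol should give the ynone without touching the terminal alkyne.

Step 2
Reactants: 2 4-methylpent-1-yn-3-one
Product: 3 triisopropyl[(4-methylpent-3-en-1-yn-3-yl)oxy]silane
Conditions: TIPSOTf, i-Pr2NEt, CH2Cl2, 0 °C
Reagents that add atoms: triisopropylsilyl triflate, CC(C)[Si](OS(=O)(=O)C(F)(F)F)(C(C)C)C(C)C
Why: Soft enolisation of the only enolisable position (the isopropyl CH) with a silyl triflate and a hindered, non-nucleophilic amine should give the tetrasubstituted enol silyl ether without conjugate addition to the ynone.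

Step 3
Reactants: 3 triisopropyl[(4-methylpent-3-en-1-yn-3-yl)oxy]silane; 4 1-(1,4-dioxaspiro[4.5]decan-8-yl)ethan-1-one
Product: 7 8-[2-methoxy-6-methyl-5-(triisopropylsilyloxy)hept-5-en-3-yn-2-yl]-1,4-dioxaspiro[4.5]decane (racemic at C10), via lithium acetylide 5 (not isolated), via lithium alkoxide 6 (not isolated)
Conditions: n-BuLi, THF, −78 °C; then 4; then MeI, DMPU, −78 °C to 25 °C
Reagents that add atoms: iodomethane, CI
Why: Acetylide 1,2-addition to the methyl ketone followed by O-methylation of the tertiary alkoxide should install the whole five-carbon unit; the new carbinol centre C10 forms racemic, which does not matter because it is ionised in step 7.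

Step 4
Reactants: 7 8-[2-methoxy-6-methyl-5-(triisopropylsilyloxy)hept-5-en-3-yn-2-yl]-1,4-dioxaspiro[4.5]decane
Product: 8 4-[2-methoxy-6-methyl-5-(triisopropylsilyloxy)hept-5-en-3-yn-2-yl]cyclohexan-1-one (racemic at C10)
Conditions: PPTS (cat.), THF/H2O (4:1), 50 °C
Reagents that add atoms: water, O
Why: Mild acid-catalysed ketal hydrolysis should free the ring ketone while the hindered tetrasubstituted triisopropylsilyl enol ether and the uncomplexed tertiary propargylic ether survive.

Step 5
Reactants: 8 4-[2-methoxy-6-methyl-5-(triisopropylsilyloxy)hept-5-en-3-yn-2-yl]cyclohexan-1-one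
Product: 10 (4R)-4-[2-methoxy-6-methyl-5-(triisopropylsilyloxy)hept-5-en-3-yn-2-yl]cyclohex-2-en-1-one (both C10 epimers), via trimethylsilyl enol ether 9 (not isolated)
Conditions: LiN[(S)-CH(Me)Ph]2 (from the amine and n-BuLi), TMSCl, THF, −100 °C; crude 9, then Pd(OAc)2, MeCN, 25 °C
Reagents that add atoms: none
Why: Enantiotopic-proton-selective deprotonation of the conformationally locked 4-substituted cyclohexanone by the chiral lithium amide with in situ silylation should set C11 (R) under reagent control (the (R,R)-amide gives the (S)-enol ether of 4-tert-butylcyclohexanone, hence the (S,S)-amide here), and Saegusa–Ito oxidation of the more reactive trimethylsilyl enol ether carries this into the enone.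

Step 6
Reactants: 10 (4R)-4-[2-methoxy-6-methyl-5-(triisopropylsilyloxy)hept-5-en-3-yn-2-yl]cyclohex-2-en-1-one
Product: 11 hexacarbonyldicobalt complex of the alkyne of 10
Conditions: Co2(CO)8, CH2Cl2, 25 °C
Reagents that add atoms: dicobalt octacarbonyl, O=C=[Co](=C=O)(=C=O)(=C=O)[Co](=C=O)(=C=O)(=C=O)=C=O
Why: Alkyne complexation by Co2(CO)8 is selective over the enone and the enol ether, bends the alkyne so that it fits a seven-membered ring, and turns the tertiary methyl ether into a Nicholas cation precursor.

Step 7
Reactants: 11 hexacarbonyldicobalt complex of the alkyne of 10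
Product: 14 hexacarbonyldicobalt complex of longipin-8-yne-3,7-dione (C4/C5/C10/C11 configured as in 26), via bicyclic Michael adduct 12 (not isolated), via Nicholas cation 13 (not isolated)
Conditions: Tf2NH (10 mol%), CH2Cl2 (0.005 M), 4 Å MS, −78 °C, then −78 to −30 °C
Reagents that add atoms: none
Why: Proposed new method: the silyl triflimide formed in situ activates the enone, the enol silyl ether carbon C6 adds to C5 (Mukaiyama–Michael addition with silyl transfer) to give 12, whose methyl ether is then ionised to the cobalt-stabilised cation 13, which is captured by the ring enol silyl ether carbon C4 with release of i-Pr3SiOMe and the silyl catalyst. The closest known reaction type is the dicobalt-hexacarbonyl-mediated (5+2) annulation of a siloxy-enyne propargylic cation with an enol silyl ether (run here in Michael-first polarity), together with intramolecular Nicholas alkylations of enol silyl ethers, none of which has closed a four-membered ring. The seven-membered ring C5–C6–C7–C8–C9–C10–C11 closes 7-exo-trig with the bent complexed alkyne inside the ring, and the cyclobutane C4–C5–C11–C10 closes 4-exo across the C5–C11 bond, which also completes the bicyclo[3.1.1]heptanone and the second seven-membered ring through C4–C10. C5 is set cis to the C11–C10 bond because the tether lets C6 reach only that face with an attack perpendicular to the enone plane, C4 and C10 can bond only on the same face, and the planar cation erases the C10 epimer mixture, so C11 alone fixes C4, C5 and C10. The step needs conjugate addition before ionisation and C- over O-alkylation: the bulky silyl Lewis acid should prefer the unhindered enone oxygen to the tertiary ether shielded by the cluster, the cation cannot be quenched by C6 (that would need a five-membered cycloalkyne) and does not rearrange, and Nicholas cations alkylate enol silyl ethers at carbon. High dilution suppresses intermolecular capture of the cation.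

Step 8
Reactants: 14 hexacarbonyldicobalt complex of longipin-8-yne-3,7-dione
Product: 15 longipin-8-ene-3,7-dione (C4/C5/C10/C11 as in 26)
Conditions: n-Bu3SnH, benzene, 65 °C
Reagents that add atoms: none
Why: Tin hydride reductive decomplexation of a cycloheptyne–Co2(CO)6 complex, whose free alkyne cannot be released, should deliver the cis-alkene, here the C7 enone.

Step 9
Reactants: 15 longipin-8-ene-3,7-dione
Product: 17 7-oxolongipina-2,8-dien-3-yl trifluoromethanesulfonate, via potassium enolate 16 (not isolated)
Conditions: KN(SiMe3)2, THF, −78 °C; then PhNTf2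
Reagents that add atoms: N-phenylbis(trifluoromethanesulfonimide), O=S(=O)(N(c1ccccc1)S(=O)(=O)C(F)(F)F)C(F)(F)F
Why: Only C2 can be deprotonated (C4 is a bridgehead and the C7 ketone has no α- or γ-hydrogen), so enolate O-sulfonylation should give the C2=C3 enol triflate regioselectively.

Step 10
Reactants: 17 7-oxolongipina-2,8-dien-3-yl trifluoromethanesulfonate
Product: 18 longipina-2,8-dien-7-one
Conditions: MeZnCl, Pd(PPh3)4 (5 mol%), THF, 25 °C
Reagents that add atoms: methylzinc chloride, C[Zn]Cl
Why: Negishi coupling of the enol triflate should install the C3 methyl group and the C2=C3 alkene while the organozinc leaves the C7 enone untouched.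

Step 11
Reactants: 18 longipina-2,8-dien-7-one
Product: 19 (7R)-longipina-2,8-dien-7-ol
Conditions: (S)-Me-CBS (0.2 equiv), catecholborane, toluene, −78 °C
Reagents that add atoms: none
Why: Corey–Bakshi–Shibata 1,2-reduction sets C7 under catalyst control, needed because the two faces of the C7 carbonyl are nearly equivalent in the substrate; with quaternary C6 as the large group the (S)-catalyst should deliver hydride to the face on the C11 side, giving (7R), and catecholborane avoids hydroboration.

Step 12
Reactants: 19 (7R)-longipina-2,8-dien-7-ol; 20 angelic acid ((Z)-2-methylbut-2-enoic acid)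
Product: 22 (7R)-longipina-2,8-dien-7-yl angelate, via mixed anhydride 21 (not isolated)
Conditions: 20, 2,4,6-trichlorobenzoyl chloride, Et3N, toluene, 25 °C; then 19, 75 °C
Reagents that add atoms: none
Why: Yamaguchi esterification through the mixed anhydride should acylate the hindered allylic alcohol without Z-to-E isomerisation of the angelate, and no stereocentre is touched.

Step 13
Reactants: 22 (7R)-longipina-2,8-dien-7-yl angelate
Product: 23 (7R)-1-oxolongipina-2,8-dien-7-yl angelate
Conditions: Rh2(cap)4 (1 mol%), t-BuOOH, K2CO3, CH2Cl2, 25 °C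
Reagents that add atoms: tert-butyl hydroperoxide, CC(C)(C)OO
Why: Peroxyl-radical allylic oxidation should attack the only allylic methylene, C1, as in the oxidation of α-pinene to verbenone; C4–H is a bridgehead and C7–H is deactivated by its acyloxy group.

Step 14
Reactants: 23 (7R)-1-oxolongipina-2,8-dien-7-yl angelate
Product: 24 (7S,8S,9S)-8,9-dihydroxy-1-oxolongipin-2-en-7-yl angelate
Conditions: OsO4 (5 mol%), NMO, acetone/H2O (5:1), 0 °C
Reagents that add atoms: N-methylmorpholine N-oxide, C[N+]1([O-])CCOCC1; water, O
Why: Catalytic osmylation should take the only unconjugated alkene (C8=C9) and add syn from the face anti to the allylic C7 ester, which is also the less hindered face, setting C8 and C9 (8,9-cis and 7,8-trans).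

Step 15
Reactants: 24 (7S,8S,9S)-8,9-dihydroxy-1-oxolongipin-2-en-7-yl angelate; 25 (R)-2-methylbutanoic acid
Product: 26 (4R,5S,7S,8S,9S,10R,11R)-9-hydroxy-7-[(Z)-2-methylbut-2-enoyloxy]-8-[(2R)-2-methylbutanoyloxy]longipin-2-en-1-one (CNP0206166.1)
Conditions: DCC, DMAP (10 mol%), CH2Cl2, 0 °C
Reagents that add atoms: none
Why: Steglich esterification should acylate the C8 hydroxyl selectively because the C9 hydroxyl is neopentylic (next to quaternary C10 on the cyclobutane), and the mild conditions leave the acid's stereocentre intact.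

Compound list
1 | 4-methylpent-1-yn-3-ol (racemic) | CC(C)C(O)C#C | starting material
2 | 4-methylpent-1-yn-3-one | CC(C)C(=O)C#C | intermediate
3 | triisopropyl[(4-methylpent-3-en-1-yn-3-yl)oxy]silane | CC(C)=C(O[Si](C(C)C)(C(C)C)C(C)C)C#C | intermediate
4 | 1-(1,4-dioxaspiro[4.5]decan-8-yl)ethan-1-one | CC(=O)C1CCC2(CC1)OCCO2 | starting material
5 | [4-methyl-3-(triisopropylsilyloxy)pent-3-en-1-yn-1-yl]lithium (not isolated) | [Li]C#CC(O[Si](C(C)C)(C(C)C)C(C)C)=C(C)C | intermediate
6 | lithium 2-(1,4-dioxaspiro[4.5]decan-8-yl)-6-methyl-5-(triisopropylsilyloxy)hept-5-en-3-yn-2-olate (not isolated) | [Li]OC(C)(C#CC(O[Si](C(C)C)(C(C)C)C(C)C)=C(C)C)C1CCC2(CC1)OCCO2 | intermediate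
7 | 8-[2-methoxy-6-methyl-5-(triisopropylsilyloxy)hept-5-en-3-yn-2-yl]-1,4-dioxaspiro[4.5]decane (racemic at C10) | COC(C)(C#CC(O[Si](C(C)C)(C(C)C)C(C)C)=C(C)C)C1CCC2(CC1)OCCO2 | intermediate
8 | 4-[2-methoxy-6-methyl-5-(triisopropylsilyloxy)hept-5-en-3-yn-2-yl]cyclohexan-1-one (racemic at C10) | COC(C)(C#CC(O[Si](C(C)C)(C(C)C)C(C)C)=C(C)C)C1CCC(=O)CC1 | intermediate
9 | trimethyl{[(4R)-4-(2-methoxy-6-methyl-5-(triisopropylsilyloxy)hept-5-en-3-yn-2-yl)cyclohex-1-en-1-yl]oxy}silane (both C10 epimers; not isolated) | C[Si](C)(C)OC1=CC[C@@H](CC1)C(C)(OC)C#CC(O[Si](C(C)C)(C(C)C)C(C)C)=C(C)C | intermediate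
10 | (4R)-4-[2-methoxy-6-methyl-5-(triisopropylsilyloxy)hept-5-en-3-yn-2-yl]cyclohex-2-en-1-one (both C10 epimers) | O=C1C=C[C@@H](CC1)C(C)(OC)C#CC(O[Si](C(C)C)(C(C)C)C(C)C)=C(C)C | intermediate
11 | hexacarbonyldicobalt complex of the alkyne of 10 (drawn as the dicobaltatetrahedrane) | O=C1C=C[C@@H](CC1)C(C)(OC)C23C4(C(O[Si](C(C)C)(C(C)C)C(C)C)=C(C)C)[Co]2(=C=O)(=C=O)(=C=O)[Co]34(=C=O)(=C=O)=C=O | intermediate
12 | cis-fused bicyclic Michael adduct: Co2(CO)6-complexed cycloheptynone (C5–C6 bond formed, C10 still OMe) fused to the ring triisopropylsilyl enol ether C3=C4 (not isolated) | O=C1C45C6(C(C)(OC)[C@@H]3CCC(O[Si](C(C)C)(C(C)C)C(C)C)=C[C@@H]3C1(C)C)[Co]4(=C=O)(=C=O)(=C=O)[Co]56(=C=O)(=C=O)=C=O | intermediate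
13 | cobalt-stabilised tertiary propargylic cation at C10 derived from 12 (not isolated) | O=C1C45C6([C+](C)[C@@H]3CCC(O[Si](C(C)C)(C(C)C)C(C)C)=C[C@@H]3C1(C)C)[Co]4(=C=O)(=C=O)(=C=O)[Co]56(=C=O)(=C=O)=C=O | intermediate
14 | hexacarbonyldicobalt complex of longipin-8-yne-3,7-dione (ring stereocentres as in 26) | O=C1C45C6([C@@]2(C)[C@@H]3CCC(=O)[C@H]2[C@@H]3C1(C)C)[Co]4(=C=O)(=C=O)(=C=O)[Co]56(=C=O)(=C=O)=C=O | intermediate
15 | longipin-8-ene-3,7-dione (ring stereocentres as in 26) | O=C1C=C[C@@]2(C)[C@@H]3CCC(=O)[C@H]2[C@@H]3C1(C)C | intermediate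
16 | potassium 7-oxolongipina-2,8-dien-3-olate (not isolated) | O=C1C=C[C@@]2(C)[C@@H]3CC=C(O[K])[C@H]2[C@@H]3C1(C)C | intermediate
17 | 7-oxolongipina-2,8-dien-3-yl trifluoromethanesulfonate | O=C1C=C[C@@]2(C)[C@@H]3CC=C(OS(=O)(=O)C(F)(F)F)[C@H]2[C@@H]3C1(C)C | intermediate
18 | longipina-2,8-dien-7-one | O=C1C=C[C@@]2(C)[C@@H]3CC=C(C)[C@H]2[C@@H]3C1(C)C | intermediate
19 | (7R)-longipina-2,8-dien-7-ol | O[C@@H]1C=C[C@@]2(C)[C@@H]3CC=C(C)[C@H]2[C@@H]3C1(C)C | intermediate
20 | angelic acid ((Z)-2-methylbut-2-enoic acid) | C/C=C(/C)C(=O)O | starting material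
21 | angelic 2,4,6-trichlorobenzoic anhydride (not isolated) | C/C=C(/C)C(=O)OC(=O)c1c(Cl)cc(Cl)cc1Cl | intermediate
22 | (7R)-longipina-2,8-dien-7-yl angelate | C/C=C(/C)C(=O)O[C@@H]1C=C[C@@]2(C)[C@@H]3CC=C(C)[C@H]2[C@@H]3C1(C)C | intermediate
23 | (7R)-1-oxolongipina-2,8-dien-7-yl angelate | C/C=C(/C)C(=O)O[C@@H]1C=C[C@@]2(C)[C@@H]3C(=O)C=C(C)[C@H]2[C@@H]3C1(C)C | intermediate
24 | (7S,8S,9S)-8,9-dihydroxy-1-oxolongipin-2-en-7-yl angelate | C/C=C(/C)C(=O)O[C@@H]1[C@@H](O)[C@@H](O)[C@@]2(C)[C@@H]3C(=O)C=C(C)[C@H]2[C@@H]3C1(C)C | intermediate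
25 | (R)-2-methylbutanoic acid | CC[C@@H](C)C(=O)O | starting material
26 | (4R,5S,7S,8S,9S,10R,11R)-9-hydroxy-7-[(Z)-2-methylbut-2-enoyloxy]-8-[(2R)-2-methylbutanoyloxy]longipin-2-en-1-one (CNP0206166.1) | C/C=C(/C)C(=O)O[C@@H]1[C@@H](OC(=O)[C@H](C)CC)[C@@H](O)[C@@]2(C)[C@@H]3C(=O)C=C(C)[C@H]2[C@@H]3C1(C)C | target

Total step count: 15
Longest linear sequence: 15 steps (from 1; compounds 4, 20 and 25 enter as purchased materials)

Steps most likely to fail

1. Step 7 (new method). The C10 ether may ionise before the conjugate addition, and the cation may then lose a proton towards C11, which would erase the only stereocentre. Alternatively the cation formed after the first ring closure may lose a proton instead of closing the four-membered ring. Fallback, setting out from 11 and returning at 14: the two bonds are made in two separate known operations with orthogonal triggers. First the C7 enolate is unmasked without any Lewis acid by Bu4N[Ph3SiF2] (THF, −78 °C), so the ether cannot ionise; the fluoride-triggered intramolecular Michael addition closes the seven-membered ring and TMSCl traps the ring enolate as the bicyclic trimethylsilyl enol ether F1, which is isolated. Then F1 is ionised on its own with TMSOTf (20 mol%, CH2Cl2, −78 to −20 °C) in an intramolecular Nicholas alkylation of the enol silyl ether to give 14. This second operation still closes the four-membered ring, so it removes the ordering risk but not the ring-closure risk.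

2. Step 11. Facial discrimination may be weak or reversed, because both carbonyl substituents (quaternary C6 and the alkene carbon C8) are large for the oxazaborolidine. Fallback, setting out from 18 and returning at 19: a non-selective Luche reduction (NaBH4, CeCl3·7H2O, MeOH, −40 °C) should give 19 together with its C7 epimer, (7S)-longipina-2,8-dien-7-ol F2. The two are separated by chromatography and F2 is re-oxidised with MnO2 (CH2Cl2) to 18 and recycled.

3. Step 15. O9 may be acylated in competition, both hydroxyls may be acylated, or the C7 angelate may migrate to O8 under the basic conditions. Fallback, setting out from 24 and returning at 26: tin-mediated regioselective acylation. Diol 24 is converted with Bu2SnO (toluene, reflux, water removal) into the 8,9-O-dibutylstannylene acetal F3, which is acylated at the less hindered O8 without added base by (R)-2-methylbutanoyl chloride F4 (made from 25 with oxalyl chloride and cat. DMF in CH2Cl2 at 0 °C).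

Further compounds
F1 | step 7 | bicyclic Michael adduct as its ring trimethylsilyl enol ether (Co2(CO)6 complex, C10 still OMe) | O=C1C45C6(C(C)(OC)[C@@H]3CCC(O[Si](C)(C)C)=C[C@@H]3C1(C)C)[Co]4(=C=O)(=C=O)(=C=O)[Co]56(=C=O)(=C=O)=C=O
F2 | step 11 | (7S)-longipina-2,8-dien-7-ol | O[C@H]1C=C[C@@]2(C)[C@@H]3CC=C(C)[C@H]2[C@@H]3C1(C)C
F3 | step 15 | 8,9-O-dibutylstannylene acetal of 24 | C/C=C(/C)C(=O)O[C@@H]1[C@H]4O[Sn](CCCC)(CCCC)O[C@H]4[C@@]2(C)[C@@H]3C(=O)C=C(C)[C@H]2[C@@H]3C1(C)C
F4 | step 15 | (R)-2-methylbutanoyl chloride | CC[C@@H](C)C(Cl)=O
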